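## Retrosynthetic overview

1. Feature: in each flavan unit, C2 carries the phenyl group and O1 and is tied to arene carbon C4a by the methylenes C3 and C4. C2–C3 is therefore taken from a vinylboron unit that receives phenyl at C2 and the benzylic carbon C4 at C3.
2. Target 23 ⇐ debenzylation ⇐ double O1–C2 Mitsunobu closure (inversion) of (R,R)-diol 21 ⇐ C–B oxidation (retention) of bis-boronate 19.
3. 19 ⇐ twofold three-component coupling of bis(chloromethyl)arene 15, vinylboronic ester 16 and phenyllithium 17 (two C3–C4 bonds, two C2–phenyl bonds, two stereocentres, no ring).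
4. 15 ⇐ bis-aldehyde 12 ⇐ CH2 bridge from C8 of unit A to C6 of unit B, built by two Suzuki couplings of CH2(Bpin)2 with iodides 4 and 9. The unsymmetrical linkage is fixed by the cap on the oxygen between formyl group and iodide: methoxymethyl (future O1) in unit A from 1, methyl (C5–OMe) in unit B from 5.
5. Ring order: both benzene rings are purchased; the two pyran rings close last and together, in step 15.

Key step: step 12

Remark on the structure: the halves are joined unsymmetrically. Unit A is bridged at C8 (between C7–OH and C8a) and unit B at C6 (between C5–OMe and C7–OH); both C2 centres are (S). Locants C2–C8a are flavan locants throughout.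

Assumption on the catalyst: the (S,S)-antipode of N,N′-dimethyl-1,2-diphenylethane-1,2-diamine is taken to deliver the (R)-boronates. The sense of induction is to be checked on a simple 2,6-dialkoxybenzyl chloride, and the mirror-image ligand used if it is the opposite.

## Route

Step 1
Reactants: 1 2,4-dihydroxy-6-methoxybenzaldehyde
Product: 2 4-(benzyloxy)-2-hydroxy-6-methoxybenzaldehyde
Conditions: BnBr (1.05 equiv), K2CO3, acetone, rt to 50 °C
Reagents that add atoms: benzyl bromide, BrCc1ccccc1
Why: Williamson etherification, in which the 4-hydroxyl para to the formyl group is the more acidic and is not held in the hydrogen bond that deactivates the 2-hydroxyl, so one equivalent of benzyl bromide should alkylate it selectively.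

Step 2
Reactants: 2 4-(benzyloxy)-2-hydroxy-6-methoxybenzaldehyde
Product: 3 4-(benzyloxy)-2-hydroxy-3-iodo-6-methoxybenzaldehyde
Conditions: NIS (1.0 equiv), DMF, 0 °C to rt, dark
Reagents that add atoms: N-iodosuccinimide, O=C1CCC(=O)N1I
Why: Electrophilic aromatic iodination, in which the free chelated phenol directs iodine to its only open ortho position C3 (future C8 of unit A), the competing C5 being flanked by the benzyloxy and methoxy groups.

Step 3
Reactants: 3 4-(benzyloxy)-2-hydroxy-3-iodo-6-methoxybenzaldehyde
Product: 4 4-(benzyloxy)-3-iodo-6-methoxy-2-(methoxymethoxy)benzaldehyde (unit A iodide)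
Conditions: NaH, MOMCl, DMF, 0 °C to rt
Reagents that add atoms: chloromethyl methyl ether, COCCl
Why: Williamson-type O-alkylation of the sodium phenoxide by the reactive chloromethyl ether caps the hindered chelated hydroxyl with the group that later frees the O1 phenol of unit A.

Step 4
Reactants: 5 2,4,6-trihydroxybenzaldehyde
Product: 6 4-(benzyloxy)-2,6-dihydroxybenzaldehyde
Conditions: BnBr (1.0 equiv), K2CO3 (1.0 equiv), DMF, 0 °C to rt
Reagents that add atoms: benzyl bromide, BrCc1ccccc1
Why: Williamson etherification, in which the 4-hydroxyl para to the formyl group reacts first because the two equivalent ortho hydroxyls are chelated to the aldehyde.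

Step 5
Reactants: 6 4-(benzyloxy)-2,6-dihydroxybenzaldehyde
Product: 7 4-(benzyloxy)-2-hydroxy-6-(methoxymethoxy)benzaldehyde
Conditions: MOMCl (1.05 equiv), K2CO3, acetone, 0 °C to rt
Reagents that add atoms: chloromethyl methyl ether, COCCl
Why: Desymmetrising mono-protection (Williamson-type), in which the two ortho hydroxyls are equivalent and the one left after the first alkylation is fully engaged in the hydrogen bond to the aldehyde, so the reaction should stop at the mono-ether.

Step 6
Reactants: 7 4-(benzyloxy)-2-hydroxy-6-(methoxymethoxy)benzaldehyde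
Product: 8 4-(benzyloxy)-2-hydroxy-3-iodo-6-(methoxymethoxy)benzaldehyde
Conditions: NIS (1.0 equiv), DMF, 0 °C to rt, dark
Reagents that add atoms: N-iodosuccinimide, O=C1CCC(=O)N1I
Why: Electrophilic aromatic iodination ortho to the remaining chelated phenol places iodine at C3 (future C6 of unit B), the para site being flanked by two alkoxy groups.

Step 7
Reactants: 8 4-(benzyloxy)-2-hydroxy-3-iodo-6-(methoxymethoxy)benzaldehyde
Product: 9 4-(benzyloxy)-3-iodo-2-methoxy-6-(methoxymethoxy)benzaldehyde (unit B iodide)
Conditions: MeI, K2CO3, DMF, 40 °C
Reagents that add atoms: iodomethane, CI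
Why: Williamson methylation of the last chelated phenol fixes the C5 methoxy group next to the future bridge, which is what makes unit B the 6-linked half.

Step 8
Reactants: 4 unit A iodide; 10 bis(pinacolato)borylmethane
Product: 11 4-(benzyloxy)-6-methoxy-2-(methoxymethoxy)-3-[(pinacolatoboryl)methyl]benzaldehyde (unit A benzylboronate)
Conditions: 10 (1.5 equiv), Pd[P(t-Bu)3]2 (5 mol%), 8 M aq KOH, dioxane, rt
Reagents that add atoms: none
Why: Chemoselective Suzuki–Miyaura coupling of a geminal diborylmethane, in which hydroxide activates one boron of 10 and the second boryl group assists transmetalation, so the aryl iodide becomes a benzylboronate that does not couple further at room temperature.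

Step 9
Reactants: 11 unit A benzylboronate; 9 unit B iodide
Product: 12 4-(benzyloxy)-3-{[6-(benzyloxy)-3-formyl-2-methoxy-4-(methoxymethoxy)phenyl]methyl}-6-methoxy-2-(methoxymethoxy)benzaldehyde (bridged bis-aldehyde)
Conditions: Pd(OAc)2 (5 mol%), SPhos (10 mol%), K3PO4, toluene/H2O, 80 °C
Reagents that add atoms: none
Why: sp3–sp2 Suzuki–Miyaura coupling of the benzylboronate with the di-ortho-substituted aryl iodide under a bulky biarylphosphine joins C8 of unit A to C6 of unit B through the methylene, and both aldehydes are inert to the conditions.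

Step 10
Reactants: 12 bridged bis-aldehyde
Product: 13 bridged bis(hydroxymethyl)arene
Conditions: NaBH4, THF/MeOH, 0 °C
Reagents that add atoms: none
Why: Borohydride reduction converts both aryl aldehydes into benzylic alcohols and leaves the ethers and acetals untouched.

Step 11
Reactants: 13 bridged bis(hydroxymethyl)arene
Product: 15 bridged bis(chloromethyl)arene (C7 benzyl ethers; C8a methoxymethyl ethers), via bis-mesylate 14 (not isolated)
Conditions: MsCl, Et3N, LiCl, THF, −20 to 0 °C; cold NaHCO3 wash, no chromatography, used at once
Reagents that add atoms: methanesulfonyl chloride, CS(=O)(=O)Cl; lithium chloride, [Li+].[Cl-]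
Why: Mesylation followed by in situ SN2 displacement with chloride under basic, non-ionising conditions gives both benzylic chlorides, which are very electron-rich and are therefore kept cold and taken on without purification.

Step 12
Reactants: 15 bridged bis(chloromethyl)arene; 16 vinylboronic acid pinacol ester; 17 phenyllithium
Product: 19 bridged bis[(R)-3-aryl-1-phenylpropyl pinacol boronate], via lithium phenyl(vinyl)pinacolatoborate 18 (not isolated)
Conditions: 16 (2.6 equiv), 17 (2.5 equiv), Et2O, 0 °C; then NiBr2(dme) (10 mol%), (S,S)-N,N′-dimethyl-1,2-diphenylethane-1,2-diamine (12 mol%), slow addition of 15, THF, 0 °C to rt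
Reagents that add atoms: none
Why: Proposed new method: phenyllithium adds to the boron of 16 to give ate complex 18, NiBr2(dme) is reduced in situ to a zerovalent nickel–diamine species that inserts into each benzylic C–Cl bond, the benzylnickel so formed binds the vinyl group of 18 and induces a 1,2-shift of phenyl from boron to the adjacent carbon anti to nickel, and C(sp3)–C(sp3) reductive elimination then joins C4 to C3. The closest known reaction type is the nickel- or palladium-catalysed enantioselective conjunctive cross-coupling of vinylboron ate complexes with aryl, alkenyl and alkyl electrophiles, in which benzylic chlorides have not been used. No ring is closed in this step. Each new C2 stereocentre is set under catalyst control by the chiral diamine on nickel, which selects the alkene face that is bound while phenyl migrates to the opposite face; the two remote sites react independently, so the (R,R) isomer should dominate and the minor diastereomers are removed by chromatography. The step needs oxidative addition to outrun uncatalysed ionisation of the electron-rich chlorides (which would give racemic product by electrophile-induced migration, or self-alkylation) and benzylic homocoupling; the chloride leaving group, the ether solvent, the low temperature, the slow addition of 15 and the flanking ortho oxygens, which can chelate nickel and shield the benzylic carbon, are relied on for this.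

Step 13
Reactants: 19 bridged bis-boronate
Product: 20 bridged bis-boronate with free C8a phenols
Conditions: HCl (1.25 M in MeOH), THF, 40 °C; crude product taken on
Reagents that add atoms: none
Why: Acid-catalysed acetal methanolysis removes both methoxymethyl ethers while the C–B bonds, benzyl ethers and methyl ethers persist, and doing this before the oxidation keeps acid away from the later benzylic carbinols, which could otherwise ionise and cyclise with loss of configuration.

Step 14
Reactants: 20 bridged bis-boronate with free C8a phenols
Product: 21 bridged bis[(R)-3-aryl-1-phenylpropan-1-ol] with free C8a phenols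
Conditions: 30% H2O2, 3 M NaOH, THF, 0 °C
Reagents that add atoms: hydrogen peroxide, OO
Why: Alkaline peroxide oxidation of the secondary benzylic boronates proceeds by 1,2-migration of carbon from boron to oxygen with retention, giving the (R,R)-diol.

Step 15
Reactants: 21 bridged (R,R)-diol diphenol
Product: 22 (2S,2′S)-7,7′-di-O-benzyl bisflavan
Conditions: PPh3, DIAD, THF (0.01 M), 0 °C to rt
Reagents that add atoms: none
Why: Double intramolecular Mitsunobu etherification, in which each C8a phenol displaces the activated benzylic oxygen of its own side chain in a 6-exo-tet SN2 closure with inversion, turns the (R)-carbinols into (S)-configured C2 centres; the C7 oxygens are blocked as benzyl ethers and the unactivated phenyl group disfavours ionisation.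

Step 16
Reactants: 22 (2S,2′S)-7,7′-di-O-benzyl bisflavan
Product: 23 CNP0178097.1, (2S,2′S)-8,6′-methylene-bridged bis(7-hydroxy-5-methoxyflavan)
Conditions: H2 (1 atm), 10% Pd/C, EtOAc/MeOH, rt, stopped after two equivalents of H2
Reagents that add atoms: none
Why: Catalytic hydrogenolysis cleaves the two aryl benzyl ethers under neutral conditions that leave the benzylic C2–O1 bonds of the flavans and both stereocentres intact.

## Compound list

1 | 2,4-dihydroxy-6-methoxybenzaldehyde | COc1cc(O)cc(O)c1C=O | starting material
2 | 4-(benzyloxy)-2-hydroxy-6-methoxybenzaldehyde | COc1cc(OCc2ccccc2)cc(O)c1C=O | intermediate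
3 | 4-(benzyloxy)-2-hydroxy-3-iodo-6-methoxybenzaldehyde | COc1cc(OCc2ccccc2)c(I)c(O)c1C=O | intermediate
4 | 4-(benzyloxy)-3-iodo-6-methoxy-2-(methoxymethoxy)benzaldehyde (unit A iodide) | COc1cc(OCc2ccccc2)c(I)c(OCOC)c1C=O | intermediate
5 | 2,4,6-trihydroxybenzaldehyde | O=Cc1c(O)cc(O)cc1O | starting material
6 | 4-(benzyloxy)-2,6-dihydroxybenzaldehyde | O=Cc1c(O)cc(OCc2ccccc2)cc1O | intermediate
7 | 4-(benzyloxy)-2-hydroxy-6-(methoxymethoxy)benzaldehyde | COCOc1cc(OCc2ccccc2)cc(O)c1C=O | intermediate
8 | 4-(benzyloxy)-2-hydroxy-3-iodo-6-(methoxymethoxy)benzaldehyde | COCOc1cc(OCc2ccccc2)c(I)c(O)c1C=O | intermediate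
9 | 4-(benzyloxy)-3-iodo-2-methoxy-6-(methoxymethoxy)benzaldehyde (unit B iodide) | COCOc1cc(OCc2ccccc2)c(I)c(OC)c1C=O | intermediate
10 | bis(pinacolato)borylmethane | CC1(C)OB(CB2OC(C)(C)C(C)(C)O2)OC1(C)C | starting material
11 | 4-(benzyloxy)-6-methoxy-2-(methoxymethoxy)-3-[(pinacolatoboryl)methyl]benzaldehyde (unit A benzylboronate) | COc1cc(OCc2ccccc2)c(CB2OC(C)(C)C(C)(C)O2)c(OCOC)c1C=O | intermediate
12 | bridged bis-aldehyde (CH2 from C8 of unit A to C6 of unit B; C7 benzyl ethers, C8a methoxymethyl ethers) | COc1cc(OCc2ccccc2)c(Cc2c(OCc3ccccc3)cc(OCOC)c(C=O)c2OC)c(OCOC)c1C=O | intermediate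
13 | bridged bis(hydroxymethyl)arene | COc1cc(OCc2ccccc2)c(Cc2c(OCc3ccccc3)cc(OCOC)c(CO)c2OC)c(OCOC)c1CO | intermediate
14 | bridged bis-mesylate (not isolated) | COc1cc(OCc2ccccc2)c(Cc2c(OCc3ccccc3)cc(OCOC)c(COS(C)(=O)=O)c2OC)c(OCOC)c1COS(C)(=O)=O | intermediate
15 | bridged bis(chloromethyl)arene (precursor of the key step) | COc1cc(OCc2ccccc2)c(Cc2c(OCc3ccccc3)cc(OCOC)c(CCl)c2OC)c(OCOC)c1CCl | intermediate
16 | vinylboronic acid pinacol ester | C=CB1OC(C)(C)C(C)(C)O1 | starting material
17 | phenyllithium | [Li]c1ccccc1 | starting material
18 | lithium phenyl(vinyl)pinacolatoborate (ate complex, not isolated) | [Li+].C=C[B-]1(c2ccccc2)OC(C)(C)C(C)(C)O1 | intermediate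
19 | bridged bis[(R)-3-aryl-1-phenylpropyl pinacol boronate] (product of the key step) | COc1cc(OCc2ccccc2)c(Cc2c(OCc3ccccc3)cc(OCOC)c(CC[C@H](c3ccccc3)B3OC(C)(C)C(C)(C)O3)c2OC)c(OCOC)c1CC[C@H](c1ccccc1)B1OC(C)(C)C(C)(C)O1 | intermediate
20 | bridged (R,R)-bis-boronate with free C8a phenols | COc1cc(OCc2ccccc2)c(Cc2c(OCc3ccccc3)cc(O)c(CC[C@H](c3ccccc3)B3OC(C)(C)C(C)(C)O3)c2OC)c(O)c1CC[C@H](c1ccccc1)B1OC(C)(C)C(C)(C)O1 | intermediate
21 | bridged bis[(R)-3-aryl-1-phenylpropan-1-ol] with free C8a phenols | COc1cc(OCc2ccccc2)c(Cc2c(OCc3ccccc3)cc(O)c(CC[C@@H](O)c3ccccc3)c2OC)c(O)c1CC[C@@H](O)c1ccccc1 | intermediate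
22 | (2S,2′S)-7,7′-di-O-benzyl-8,6′-methylene-bridged bis(5-methoxyflavan) | COc1cc(OCc2ccccc2)c(Cc2c(OCc3ccccc3)cc3c(c2OC)CC[C@@H](c2ccccc2)O3)c2c1CC[C@@H](c1ccccc1)O2 | intermediate
23 | CNP0178097.1, (2S,2′S)-8,6′-methylene-bridged bis(7-hydroxy-5-methoxyflavan) | COc1cc(O)c(Cc2c(O)cc3c(c2OC)CC[C@@H](c2ccccc2)O3)c2c1CC[C@@H](c1ccccc1)O2 | target

## Step count and risks

Total steps: 16. Longest linear sequence: 12 (steps 4–7 and 9–16; the branch through steps 1–3 and 8 is equally long).

Steps most likely to fail:

1. Step 12 (key step). Oxidative addition may lose to ionisation of the chlorides, which would give racemic background migration or self-alkylation. Benzylic homocoupling or β-hydride elimination after the metallate shift may also intervene, and facial control by the diamine may be poor for a benzylic partner. The fallback uses known chemistry, sets out from bis-aldehyde 12 and returns at diol 21. Double Claisen–Schmidt condensation with acetophenone (KOH, EtOH) should give the bis-(E)-enone F1. Hydrogenation of both C=C bonds with H2 and RhCl(PPh3)3, which spares the benzyl ethers, gives the saturated diketone F2. HCl in MeOH removes the methoxymethyl groups to give the diphenol diketone F3. Asymmetric transfer hydrogenation with RuCl(p-cymene)[(R,R)-TsDPEN] in HCO2H/Et3N then reduces both aryl ketones to the (R)-carbinols, which is compound 21, ready for the Mitsunobu closure.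

2. Step 11. The 2,4,6-trioxygenated benzylic chlorides may ionise during formation or work-up. That would lead to alkylation of the free arene positions, attack by the neighbouring methoxymethyl oxygen, or hydrolysis. The fallback sets out from 13, avoids any benzylic halide and returns at bis-boronate 19. Methyl chloroformate and pyridine give the bis(methyl carbonate) F4, which should tolerate chromatography. Palladium-catalysed Suzuki–Miyaura coupling of the benzylic carbonates with (E)-styrylboronic acid ([Pd(C3H5)Cl]2, 1,5-bis(diphenylphosphino)pentane, K2CO3, DMF) gives the bis-(E)-cinnamyl arene F5. Enantioselective Markovnikov hydroboration of the two β-alkylstyrene units (CuCl, NaOt-Bu, the DTBM-SEGPHOS antipode that gives (R), HBpin) places boron on the phenyl-bearing carbons and delivers 19.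

3. Step 9. Coupling of two di-ortho-substituted partners may be slow, so that protodeboronation of the benzylboronate takes over. The fallback sets out from 11, replaces the palladium coupling by a cationic C–C bond formation, and returns at 12. Oxidation of 11 (NaBO3·4H2O, THF/H2O) gives the benzylic alcohol F6. Friedel–Crafts benzylation of phenol 7 at the position ortho to its chelated hydroxyl (cat. Sc(OTf)3, hexafluoroisopropanol, rt) gives the diarylmethane phenol F7; the site of attack would have to be confirmed, since the position para to the hydroxyl is also activated. Methylation of the remaining phenol (MeI, K2CO3, DMF) gives bis-aldehyde 12.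

## Further compounds

F1 | step 12 | bridged bis-(E)-enone (bis-chalcone) | COc1cc(OCc2ccccc2)c(Cc2c(OCc3ccccc3)cc(OCOC)c(/C=C/C(=O)c3ccccc3)c2OC)c(OCOC)c1/C=C/C(=O)c1ccccc1
F2 | step 12 | bridged bis(3-aryl-1-phenylpropan-1-one) | COc1cc(OCc2ccccc2)c(Cc2c(OCc3ccccc3)cc(OCOC)c(CCC(=O)c3ccccc3)c2OC)c(OCOC)c1CCC(=O)c1ccccc1
F3 | step 12 | bridged diketone with free C8a phenols | COc1cc(OCc2ccccc2)c(Cc2c(OCc3ccccc3)cc(O)c(CCC(=O)c3ccccc3)c2OC)c(O)c1CCC(=O)c1ccccc1
F4 | step 11 | bridged bis(benzylic methyl carbonate) | COc1cc(OCc2ccccc2)c(Cc2c(OCc3ccccc3)cc(OCOC)c(COC(=O)OC)c2OC)c(OCOC)c1COC(=O)OC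
F5 | step 11 | bridged bis-(E)-cinnamyl arene | COc1cc(OCc2ccccc2)c(Cc2c(OCc3ccccc3)cc(OCOC)c(C/C=C/c3ccccc3)c2OC)c(OCOC)c1C/C=C/c1ccccc1
F6 | step 9 | 4-(benzyloxy)-3-(hydroxymethyl)-6-methoxy-2-(methoxymethoxy)benzaldehyde | COc1cc(OCc2ccccc2)c(CO)c(OCOC)c1C=O
F7 | step 9 | bridged bis-aldehyde with free C5 phenol in unit B | COc1cc(OCc2ccccc2)c(Cc2c(OCc3ccccc3)cc(OCOC)c(C=O)c2O)c(OCOC)c1C=O
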